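Remark on the chemistry (assumption): the SMILES is read as the erythro (anti) arylglycerol β-aryl ether with Cα = S and Cβ = R, where Cα is the benzylic carbinol carbon, Cβ the ether carbon, Cγ the hydroxymethyl carbon and O4′ the ether oxygen on ring B.

## Structural features

The target is a flavonolignan: a 5,7-dihydroxyflavone (ring A = the dihydroxylated benzo ring, ring C = the 4-pyranone with O1, C2, C3, C4, ring B = the 3′,5′-dimethoxyphenyl ring on C2) whose O4′ is bonded to Cβ of a 1-arylpropane-1,3-diol chain Cα–Cβ–Cγ, with the 4-hydroxyphenyl ring D on Cα. There are only two stereocentres, and they are adjacent: Cα (S, secondary benzylic alcohol) and Cβ (R, alkyl aryl ether carbon), in the anti (erythro) relationship. The O4′–Cβ bond is the most hindered bond of the molecule, because O4′ lies between two ortho methoxy groups and Cβ carries both Cα and Cγ. The Cα–OH group is benzylic and para to the free phenol of ring D, so acid or heat can ionise it to a quinone methide, with epimerisation or solvolysis, and it is also open to hydrogenolysis. Cβ–H becomes acidic whenever Cα or Cγ is a carbonyl carbon, the C2=C3–C4=O enone of ring C can be reduced, and three phenols (O5, O7, ring D) must be kept apart from O4′. The real difficulty is therefore to make a hindered secondary alkyl aryl ether together with the anti Cα/Cβ pair in one absolute configuration, without ever placing a leaving group on Cβ. The key step exploits the fact that Cα(OH)–Cβ(OAr)–Cγ is an aldol retron: Cβ–Cγ can come from an α-aryloxy acetaldehyde that already carries O4′, and Cα from the ring D aldehyde, which has no α-hydrogen. Before that step Cβ is a plain CH2 group, so the O4′–Cβ bond is a primary ether that can be made at the very start on ring B alone.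

## Logic of the disconnections

13 back to 12 and 11. Bonds cut: the two benzyl C–O bonds on O5 and O7 (13 to 12) and the acyl C–O bond on the ring D oxygen (12 to 11). Ring A has to be masked by base-stable groups for the construction of ring C, and the ring D oxygen has to be an electron-poor ester during the key step. No skeletal simplification results. The demand is that both removals avoid acid, that the methanolysis is mild, and that the hydrogenolysis spares the Cα–O bond and C2=C3.

11 back to 7 and 9 through 10 (key disconnection). Bonds cut: Cα–Cβ, after Cγ is taken back from hydroxymethyl to formyl in 10. In one sentence, the route is a proline-catalysed direct anti-aldol between 7 and the non-enolisable 9. This is the only cut that removes both stereocentres at once and leaves two achiral aldehydes, one of which holds the whole flavone with the hindered ether already in place at a CH2 group. The forward step must set Cα and Cβ, absolute and relative, from the catalyst alone, must favour cross-aldol over self-aldol of 7, and must be followed by reduction of 10 before it can epimerise at Cβ or revert.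

7 back to 6. Only the oxidation level of Cγ changes. The formyl group is too sensitive to survive the base and heat of the ring C construction, so it is carried as the alcohol. The forward oxidation must stop at the aldehyde and leave the electron-rich rings alone.

6 back to 5. Bonds cut: O1–C2 of ring C, together with the C2=C3 unsaturation. Ring C is opened to an open-chain enone that carries rings A and B at its two ends. The forward step is an oxidative 6-endo ring closure that must tolerate two benzyl ethers and a primary alcohol.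

5 back to 2 and 4. Bond cut: the C=C bond that later becomes C2–C3. This separates the ring A ketone from the ring B aldehyde. The forward condensation needs base-stable masking of O5 and O7 and an aldehyde with no free phenol, which 4 provides because O4′ is already alkylated.

4 back to 3. Bond cut: O4′–Cβ. This is the hindered ether of the target, cut at the stage where Cβ is an unsubstituted CH2 group, so that it becomes an SN2 reaction of the single phenol of 3 with a primary halide. The only demand is enough heat for a di-ortho-substituted phenoxide.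

2 back to 1, and 9 back to 8. Bonds cut: two benzyl C–O bonds and one acyl C–O bond. Both are protecting-group operations on commercial phenols; in 1 the chelated hydroxyl next to the acetyl group must stay free.

## Other disconnections considered

Alternative 1: the first idea is to cut O4′–Cβ with both stereocentres already in the electrophile. Forward key step: the phenoxide of A1 (5,7-di-O-benzyltricin) displaces, with inversion at Cβ, the α-nosylate A2, which would come from asymmetric dihydroxylation of a cinnamate and α-selective sulfonylation; this gives the erythro ester A3, then ester reduction and deprotection. Ground for preferring the chosen plan: a phenoxide between two methoxy groups would have to attack a secondary carbon that bears an acidic hydrogen and has a free hydroxyl next to it. Ring closure to the glycidic ester, elimination and base-induced epimerisation at Cβ are expected to compete with the slow intermolecular SN2, so the configuration is at risk in the most hindered bond formation. A1 also needs its own flavone synthesis with extra protection of O4′. In the chosen plan the ether is made at a primary carbon and Cβ never bears a leaving group.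

Alternative 2: no skeletal cut at the key step; the two stereocentres are set as a group by dynamic kinetic resolution. Forward key step: the racemic β-keto ester A4 (from A1 by alkylation or carbene O–H insertion) is reduced by asymmetric transfer hydrogenation with RuCl(p-cymene)(TsDPEN) and HCO2H/Et3N while Cβ racemises through the enol. Ground: hydride transfer in this outer-sphere mechanism is expected to go through the conformer in which the Cβ–O bond is antiperiplanar to the incoming hydride, which leads to the syn (threo) ester A5 and not to the anti arrangement of the target. The erythro series would then need an extra inversion at the ionisable benzylic Cα, and the hindered O4′–Cβ bond would still have to be made at a secondary carbon. The aldol gives the anti pair directly.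

Alternative 3: biomimetic cut of O4′–Cβ by radical coupling. Forward key step: one-electron oxidation (anodic or enzymatic) of A6 (tricin) and A7 (4-hydroxycinnamyl alcohol), coupling of the phenoxyl radical of A6 through O4′ with Cβ of the radical of A7, and addition of water to Cα of the quinone methide A8. Ground: the route would be very short and free of protecting groups, but both radicals are achiral and A8 is planar at Cα, so the product would be racemic and an erythro/threo mixture. A7 is the more easily oxidised partner and would mainly couple with itself. A single enantiomer would need a resolution, which the chosen plan avoids.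

Key step: step 7

## Route

Step 1
Reactants: 1 1-(2,4,6-trihydroxyphenyl)ethan-1-one
Product: 2 1-[2,4-bis(benzyloxy)-6-hydroxyphenyl]ethan-1-one
Conditions: BnBr (2.1 equiv), K2CO3 (2.2 equiv), DMF, rt to 50 °C
Reagents that add atoms: benzyl bromide, BrCc1ccccc1
Why: Williamson ether synthesis; the hydroxyl next to the acetyl group is held in an intramolecular hydrogen bond and is the least nucleophilic, so two equivalents of benzyl bromide should alkylate only the other two oxygens.

Step 2
Reactants: 3 4-hydroxy-3,5-dimethoxybenzaldehyde (syringaldehyde)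
Product: 4 4-(2-hydroxyethoxy)-3,5-dimethoxybenzaldehyde
Conditions: BrCH2CH2OH (1.5 equiv), K2CO3, DMF, 80 °C
Reagents that add atoms: 2-bromoethanol, OCCBr
Why: Williamson ether synthesis at a primary carbon; this makes the O4′–Cβ bond of the target while Cβ is an unhindered CH2 group and the substrate has a single phenol, so the two ortho methoxy groups cost only rate.

Step 3
Reactants: 2 1-[2,4-bis(benzyloxy)-6-hydroxyphenyl]ethan-1-one; 4 4-(2-hydroxyethoxy)-3,5-dimethoxybenzaldehyde
Product: 5 (2E)-1-[2,4-bis(benzyloxy)-6-hydroxyphenyl]-3-[4-(2-hydroxyethoxy)-3,5-dimethoxyphenyl]prop-2-en-1-one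
Conditions: KOH (50% aq.), EtOH, rt
Reagents that add atoms: none
Why: Claisen–Schmidt condensation; 4 cannot enolise and has no phenoxide to deactivate its formyl group, and E1cB dehydration should give the (E)-enone, which is stabilised as its chelated phenoxide.

Step 4
Reactants: 5 (2E)-1-[2,4-bis(benzyloxy)-6-hydroxyphenyl]-3-[4-(2-hydroxyethoxy)-3,5-dimethoxyphenyl]prop-2-en-1-one
Product: 6 5,7-bis(benzyloxy)-2-[4-(2-hydroxyethoxy)-3,5-dimethoxyphenyl]-4H-chromen-4-one
Conditions: I2 (10 mol%), DMSO, 120 °C
Reagents that add atoms: none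
Why: Iodine-catalysed oxidative cyclisation of a 2′-hydroxychalcone: 6-endo oxa-Michael closure of ring C, α-iodination and loss of HI give the flavone, and DMSO reoxidises HI to I2; benzyl ethers are stable here and the catalytic amount of iodine should leave the primary alcohol alone.

Step 5
Reactants: 6 5,7-bis(benzyloxy)-2-[4-(2-hydroxyethoxy)-3,5-dimethoxyphenyl]-4H-chromen-4-one
Product: 7 {4-[5,7-bis(benzyloxy)-4-oxo-4H-chromen-2-yl]-2,6-dimethoxyphenoxy}acetaldehyde
Conditions: Dess–Martin periodinane (1.2 equiv), CH2Cl2, rt
Reagents that add atoms: none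
Why: Dess–Martin oxidation stops at the aldehyde under neutral, anhydrous conditions and does not touch the flavone or the aryl ethers; 7 is to be used at once in step 7 because α-aryloxy aldehydes hydrate and self-condense on storage.

Step 6
Reactants: 8 4-hydroxybenzaldehyde
Product: 9 4-formylphenyl 2,2-dimethylpropanoate
Conditions: PivCl, Et3N, 4-(dimethylamino)pyridine (cat.), CH2Cl2, 0 °C to rt
Reagents that add atoms: pivaloyl chloride, CC(C)(C)C(=O)Cl
Why: O-acylation of a phenol with nucleophilic catalysis; the pivalate turns the electron-donating phenol into a weakly electron-withdrawing group, which makes the formyl group a better aldol acceptor, and it is too hindered to acylate the amine catalyst of step 7.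

Step 7
Reactants: 7 {4-[5,7-bis(benzyloxy)-4-oxo-4H-chromen-2-yl]-2,6-dimethoxyphenoxy}acetaldehyde; 9 4-formylphenyl 2,2-dimethylpropanoate
Product: 11 4-[(1S,2R)-2-{4-[5,7-bis(benzyloxy)-4-oxo-4H-chromen-2-yl]-2,6-dimethoxyphenoxy}-1,3-dihydroxypropyl]phenyl 2,2-dimethylpropanoate, via anti-aldol aldehyde 10 (not isolated)
Conditions: 9 (5 equiv), L-proline (20 mol%), DMF, 4 °C, 7 added over 24 h; then MeOH, NaBH4, −20 to 0 °C
Reagents that add atoms: none
Why: Enamine catalysis, the closest known reaction type being the L-proline-catalysed direct anti cross-aldol of α-oxygenated acetaldehydes and of aldehydes with aromatic acceptors: L-proline condenses with the enolisable 7 to the (E)-enamine, while 9 has no α-hydrogen and can only be the acceptor. The C–C bond forms in the hydrogen-bonded chair-like transition state of proline enamine aldols, in which the carboxylic acid of the catalyst binds the carbonyl oxygen of 9. The enamine adds to the Re face of 9, which should set Cα as S, and the aryl group of 9 sits pseudo-equatorial, away from the aryloxy group on the enamine carbon, which should set Cβ anti to Cα (1S,2S in 10). Both stereocentres are thus controlled by the single stereocentre of the catalyst, and natural L-proline leads to the erythro series of the target. No ring is closed. The step needs cross-aldol over self-aldol selectivity, which is secured by keeping 7 at low concentration through slow addition into an excess of the activated acceptor 9. Because 10 can revert by retro-aldol reaction and epimerise at Cβ, it is reduced in the same flask with NaBH4, which converts the Cγ formyl group into hydroxymethyl without touching the hindered aryl pivalate or the vinylogous ester carbonyl of ring C. The descriptor at Cβ changes from S to R only because the priorities change.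

Step 8
Reactants: 11 4-[(1S,2R)-2-{4-[5,7-bis(benzyloxy)-4-oxo-4H-chromen-2-yl]-2,6-dimethoxyphenoxy}-1,3-dihydroxypropyl]phenyl 2,2-dimethylpropanoate
Product: 12 5,7-bis(benzyloxy)-2-(4-{[(1S,2R)-1,3-dihydroxy-1-(4-hydroxyphenyl)propan-2-yl]oxy}-3,5-dimethoxyphenyl)-4H-chromen-4-one
Conditions: K2CO3 (0.3 equiv), MeOH–THF, rt
Reagents that add atoms: none
Why: Base-catalysed transesterification of the aryl ester to methyl pivalate, the aryloxide being the better leaving group; no stereocentre carries an acidic hydrogen any more, and the benzylic alcohol para to the new phenoxide should not eliminate to a quinone methide at room temperature.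

Step 9
Reactants: 12 5,7-bis(benzyloxy)-2-(4-{[(1S,2R)-1,3-dihydroxy-1-(4-hydroxyphenyl)propan-2-yl]oxy}-3,5-dimethoxyphenyl)-4H-chromen-4-one
Product: 13 5,7-dihydroxy-2-(4-{[(1S,2R)-1,3-dihydroxy-1-(4-hydroxyphenyl)propan-2-yl]oxy}-3,5-dimethoxyphenyl)-4H-chromen-4-one (target)
Conditions: H2 (1 atm), Pd/C (10%), EtOAc–MeOH, rt
Reagents that add atoms: none
Why: Hydrogenolysis of the two benzyl ethers; the neutral medium and stopping at full conversion should keep the Cα benzylic alcohol and the C2=C3 bond of ring C, and neither stereocentre is touched.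

## Compound list

1 | 1-(2,4,6-trihydroxyphenyl)ethan-1-one | CC(=O)c1c(O)cc(O)cc1O | starting material
2 | 1-[2,4-bis(benzyloxy)-6-hydroxyphenyl]ethan-1-one | CC(=O)c1c(O)cc(OCc2ccccc2)cc1OCc1ccccc1 | intermediate
3 | 4-hydroxy-3,5-dimethoxybenzaldehyde (syringaldehyde) | COc1cc(C=O)cc(OC)c1O | starting material
4 | 4-(2-hydroxyethoxy)-3,5-dimethoxybenzaldehyde | COc1cc(C=O)cc(OC)c1OCCO | intermediate
5 | (2E)-1-[2,4-bis(benzyloxy)-6-hydroxyphenyl]-3-[4-(2-hydroxyethoxy)-3,5-dimethoxyphenyl]prop-2-en-1-one | COc1cc(/C=C/C(=O)c2c(O)cc(OCc3ccccc3)cc2OCc2ccccc2)cc(OC)c1OCCO | intermediate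
6 | 5,7-bis(benzyloxy)-2-[4-(2-hydroxyethoxy)-3,5-dimethoxyphenyl]-4H-chromen-4-one | COc1cc(-c2cc(=O)c3c(OCc4ccccc4)cc(OCc4ccccc4)cc3o2)cc(OC)c1OCCO | intermediate
7 | {4-[5,7-bis(benzyloxy)-4-oxo-4H-chromen-2-yl]-2,6-dimethoxyphenoxy}acetaldehyde | COc1cc(-c2cc(=O)c3c(OCc4ccccc4)cc(OCc4ccccc4)cc3o2)cc(OC)c1OCC=O | intermediate
8 | 4-hydroxybenzaldehyde | O=Cc1ccc(O)cc1 | starting material
9 | 4-formylphenyl 2,2-dimethylpropanoate | CC(C)(C)C(=O)Oc1ccc(C=O)cc1 | intermediate
10 | 4-[(1S,2S)-2-{4-[5,7-bis(benzyloxy)-4-oxo-4H-chromen-2-yl]-2,6-dimethoxyphenoxy}-1-hydroxy-3-oxopropyl]phenyl 2,2-dimethylpropanoate | COc1cc(-c2cc(=O)c3c(OCc4ccccc4)cc(OCc4ccccc4)cc3o2)cc(OC)c1O[C@H](C=O)[C@@H](O)c1ccc(OC(=O)C(C)(C)C)cc1 | intermediate (not isolated)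
11 | 4-[(1S,2R)-2-{4-[5,7-bis(benzyloxy)-4-oxo-4H-chromen-2-yl]-2,6-dimethoxyphenoxy}-1,3-dihydroxypropyl]phenyl 2,2-dimethylpropanoate | COc1cc(-c2cc(=O)c3c(OCc4ccccc4)cc(OCc4ccccc4)cc3o2)cc(OC)c1O[C@H](CO)[C@@H](O)c1ccc(OC(=O)C(C)(C)C)cc1 | intermediate
12 | 5,7-bis(benzyloxy)-2-(4-{[(1S,2R)-1,3-dihydroxy-1-(4-hydroxyphenyl)propan-2-yl]oxy}-3,5-dimethoxyphenyl)-4H-chromen-4-one | COc1cc(-c2cc(=O)c3c(OCc4ccccc4)cc(OCc4ccccc4)cc3o2)cc(OC)c1O[C@H](CO)[C@@H](O)c1ccc(O)cc1 | intermediate
13 | 5,7-dihydroxy-2-(4-{[(1S,2R)-1,3-dihydroxy-1-(4-hydroxyphenyl)propan-2-yl]oxy}-3,5-dimethoxyphenyl)-4H-chromen-4-one | COc1cc(-c2cc(=O)c3c(O)cc(O)cc3o2)cc(OC)c1O[C@H](CO)[C@@H](O)c1ccc(O)cc1 | target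

## Step count and least certain steps

Total step count: 9. Longest linear sequence: 7 steps (steps 2, 3, 4, 5, 7, 8, 9 from 3; the same length through step 1 from 1).

Step 7 (key step). Most likely to go wrong: self-aldol of 7 outruns the cross-aldol, because an α-aryloxy acetaldehyde is a stronger acceptor than an aromatic aldehyde. The anti/syn selectivity can also erode with aromatic acceptors, and retro-aldol reaction of 10 before the reduction would lower both diastereomeric and enantiomeric purity. Fallback (auxiliary-controlled anti-aldol at the imide oxidation level), which sets out from 6 and returns at 11: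
- 6 is oxidised with TEMPO (2,2,6,6-tetramethylpiperidin-1-oxyl, cat.) and PhI(OAc)2 in MeCN–H2O to the acid, {4-[5,7-bis(benzyloxy)-4-oxo-4H-chromen-2-yl]-2,6-dimethoxyphenoxy}acetic acid F1.
- F1 is converted through its pivaloyl mixed anhydride (PivCl, Et3N, THF, then (4R)-4-benzyl-1,3-oxazolidin-2-one and LiCl) into the imide, (4R)-4-benzyl-3-({4-[5,7-bis(benzyloxy)-4-oxo-4H-chromen-2-yl]-2,6-dimethoxyphenoxy}acetyl)-1,3-oxazolidin-2-one F2.
- F2 and 9 are joined in the MgCl2-catalysed anti-aldol of N-acyloxazolidinones with non-enolisable aldehydes (MgCl2 (cat.), Et3N, Me3SiCl, EtOAc, rt, then dilute acid to cleave the silyl ether). The magnesium-chelated (Z)-enolate should be attacked on the face opposite the benzyl group, which is why the (4R) auxiliary is chosen, to give the anti adduct, 4-[(1S,2S)-3-[(4R)-4-benzyl-2-oxo-1,3-oxazolidin-3-yl]-2-{4-[5,7-bis(benzyloxy)-4-oxo-4H-chromen-2-yl]-2,6-dimethoxyphenoxy}-1-hydroxy-3-oxopropyl]phenyl 2,2-dimethylpropanoate F3.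
- NaBH4 in THF–H2O removes the auxiliary reductively and gives 11.
- Because this fallback leaves from 6, it also avoids isolating 7.

Step 4. Most likely to go wrong: HI formed from I2 at 120 °C iodinates or oxidises the primary alcohol, or cleaves the benzyl ether on O5. Fallback (ring closure and dehydrogenation as two separate operations), which sets out from 5 and returns at 6: NaOAc in refluxing EtOH closes ring C by oxa-Michael addition to the flavanone, (2RS)-5,7-bis(benzyloxy)-2-[4-(2-hydroxyethoxy)-3,5-dimethoxyphenyl]-2,3-dihydro-4H-chromen-4-one F4, which is dehydrogenated with 2,3-dichloro-5,6-dicyano-1,4-benzoquinone in 1,4-dioxane at reflux to 6.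

Step 5. Most likely to go wrong: over-oxidation, hydration and self-condensation of the α-aryloxy aldehyde during oxidation and isolation. Fallback (the aldehyde is released by glycol cleavage instead of alcohol oxidation), which sets out from 3 and returns at 7:
- 3 is alkylated with 3-chloropropane-1,2-diol (K2CO3, DMF, 90 °C) to the glycerol ether, 4-(2,3-dihydroxypropoxy)-3,5-dimethoxybenzaldehyde F5.
- Condensation of F5 with 2 under the conditions of step 3 gives the enone, (2E)-1-[2,4-bis(benzyloxy)-6-hydroxyphenyl]-3-[4-(2,3-dihydroxypropoxy)-3,5-dimethoxyphenyl]prop-2-en-1-one F6.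
- Oxidative cyclisation as in step 4 gives the flavone diol, 5,7-bis(benzyloxy)-2-[4-(2,3-dihydroxypropoxy)-3,5-dimethoxyphenyl]-4H-chromen-4-one F7.
- NaIO4 in THF–H2O at 0 °C cleaves the diol of F7 to 7 with loss of formaldehyde, in a neutral medium that cannot oxidise the aldehyde further.

Step 9. Most likely to go wrong: hydrogenolysis of the benzylic Cα–O bond, which is activated by the free para phenol of ring D, or saturation of C2=C3, in competition with benzyl ether cleavage. Fallback (the order of the two deprotections is reversed, so that the hydrogenolysis runs while ring D still carries the electron-withdrawing pivalate), which sets out from 11 and returns at 13: 11 is hydrogenolysed (H2, Pd/C, EtOAc) to the dihydroxyflavone pivalate, 4-[(1S,2R)-2-[4-(5,7-dihydroxy-4-oxo-4H-chromen-2-yl)-2,6-dimethoxyphenoxy]-1,3-dihydroxypropyl]phenyl 2,2-dimethylpropanoate F8, and the pivalate of F8 is then removed with K2CO3 in MeOH to give 13.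

## Further compounds

F1 | step 7 | {4-[5,7-bis(benzyloxy)-4-oxo-4H-chromen-2-yl]-2,6-dimethoxyphenoxy}acetic acid | COc1cc(-c2cc(=O)c3c(OCc4ccccc4)cc(OCc4ccccc4)cc3o2)cc(OC)c1OCC(=O)O
F2 | step 7 | (4R)-4-benzyl-3-({4-[5,7-bis(benzyloxy)-4-oxo-4H-chromen-2-yl]-2,6-dimethoxyphenoxy}acetyl)-1,3-oxazolidin-2-one | COc1cc(-c2cc(=O)c3c(OCc4ccccc4)cc(OCc4ccccc4)cc3o2)cc(OC)c1OCC(=O)N1[C@H](Cc2ccccc2)COC1=O
F3 | step 7 | 4-[(1S,2S)-3-[(4R)-4-benzyl-2-oxo-1,3-oxazolidin-3-yl]-2-{4-[5,7-bis(benzyloxy)-4-oxo-4H-chromen-2-yl]-2,6-dimethoxyphenoxy}-1-hydroxy-3-oxopropyl]phenyl 2,2-dimethylpropanoate | COc1cc(-c2cc(=O)c3c(OCc4ccccc4)cc(OCc4ccccc4)cc3o2)cc(OC)c1O[C@H](C(=O)N1[C@H](Cc2ccccc2)COC1=O)[C@@H](O)c1ccc(OC(=O)C(C)(C)C)cc1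
F4 | step 4 | (2RS)-5,7-bis(benzyloxy)-2-[4-(2-hydroxyethoxy)-3,5-dimethoxyphenyl]-2,3-dihydro-4H-chromen-4-one | COc1cc(C2CC(=O)c3c(OCc4ccccc4)cc(OCc4ccccc4)cc3O2)cc(OC)c1OCCO
F5 | step 5 | 4-(2,3-dihydroxypropoxy)-3,5-dimethoxybenzaldehyde (racemic) | COc1cc(C=O)cc(OC)c1OCC(O)CO
F6 | step 5 | (2E)-1-[2,4-bis(benzyloxy)-6-hydroxyphenyl]-3-[4-(2,3-dihydroxypropoxy)-3,5-dimethoxyphenyl]prop-2-en-1-one (racemic) | COc1cc(/C=C/C(=O)c2c(O)cc(OCc3ccccc3)cc2OCc2ccccc2)cc(OC)c1OCC(O)CO
F7 | step 5 | 5,7-bis(benzyloxy)-2-[4-(2,3-dihydroxypropoxy)-3,5-dimethoxyphenyl]-4H-chromen-4-one (racemic) | COc1cc(-c2cc(=O)c3c(OCc4ccccc4)cc(OCc4ccccc4)cc3o2)cc(OC)c1OCC(O)CO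
F8 | step 9 | 4-[(1S,2R)-2-[4-(5,7-dihydroxy-4-oxo-4H-chromen-2-yl)-2,6-dimethoxyphenoxy]-1,3-dihydroxypropyl]phenyl 2,2-dimethylpropanoate | COc1cc(-c2cc(=O)c3c(O)cc(O)cc3o2)cc(OC)c1O[C@H](CO)[C@@H](O)c1ccc(OC(=O)C(C)(C)C)cc1
A1 | alternative 1 | 5,7-bis(benzyloxy)-2-(4-hydroxy-3,5-dimethoxyphenyl)-4H-chromen-4-one | COc1cc(-c2cc(=O)c3c(OCc4ccccc4)cc(OCc4ccccc4)cc3o2)cc(OC)c1O
A2 | alternative 1 | ethyl (2R,3S)-3-[4-(benzyloxy)phenyl]-3-hydroxy-2-{[(4-nitrophenyl)sulfonyl]oxy}propanoate | CCOC(=O)[C@H](OS(=O)(=O)c1ccc(cc1)[N+](=O)[O-])[C@@H](O)c1ccc(OCc2ccccc2)cc1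
A3 | alternative 1 | ethyl (2S,3S)-3-[4-(benzyloxy)phenyl]-2-{4-[5,7-bis(benzyloxy)-4-oxo-4H-chromen-2-yl]-2,6-dimethoxyphenoxy}-3-hydroxypropanoate | COc1cc(-c2cc(=O)c3c(OCc4ccccc4)cc(OCc4ccccc4)cc3o2)cc(OC)c1O[C@H](C(=O)OCC)[C@@H](O)c1ccc(OCc2ccccc2)cc1
A4 | alternative 2 | ethyl (2RS)-3-[4-(benzyloxy)phenyl]-2-{4-[5,7-bis(benzyloxy)-4-oxo-4H-chromen-2-yl]-2,6-dimethoxyphenoxy}-3-oxopropanoate | COc1cc(-c2cc(=O)c3c(OCc4ccccc4)cc(OCc4ccccc4)cc3o2)cc(OC)c1OC(C(=O)OCC)C(=O)c1ccc(OCc2ccccc2)cc1
A5 | alternative 2 | ethyl (2S,3R)-3-[4-(benzyloxy)phenyl]-2-{4-[5,7-bis(benzyloxy)-4-oxo-4H-chromen-2-yl]-2,6-dimethoxyphenoxy}-3-hydroxypropanoate | COc1cc(-c2cc(=O)c3c(OCc4ccccc4)cc(OCc4ccccc4)cc3o2)cc(OC)c1O[C@H](C(=O)OCC)[C@H](O)c1ccc(OCc2ccccc2)cc1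
A6 | alternative 3 | 5,7-dihydroxy-2-(4-hydroxy-3,5-dimethoxyphenyl)-4H-chromen-4-one (tricin) | COc1cc(-c2cc(=O)c3c(O)cc(O)cc3o2)cc(OC)c1O
A7 | alternative 3 | 4-[(1E)-3-hydroxyprop-1-en-1-yl]phenol | OC/C=C/c1ccc(O)cc1
A8 | alternative 3 | 5,7-dihydroxy-2-(4-{[(2RS)-1-hydroxy-3-(4-oxocyclohexa-2,5-dien-1-ylidene)propan-2-yl]oxy}-3,5-dimethoxyphenyl)-4H-chromen-4-one | COc1cc(-c2cc(=O)c3c(O)cc(O)cc3o2)cc(OC)c1OC(CO)C=C1C=CC(=O)C=C1
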